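(The data were generated by integration for an exercise, noise included.)

| flask | solid substrate | coupling partner | remark | time |
|---|---|---|---|---|
| birch | 0.070 M | 0.0475 M | run made earlier |  |
| oak | 0.11 M | 0.0475 M | run made earlier |  |
| elm | 0.050 M | 0.095 M | run made earlier |  |
| flask | 0.050 M | 0.0475 M |  | 4.0 h |

| run | time / h | target / % |
|---|---|---|
| birch | 1.33 | 5 |
| birch | 2.50 | 10 |
| birch | 4.00 | 16 |
| birch | 5.00 | 19 |
| oak | 1.33 | 5 |
| oak | 2.50 | 7 |
| oak | 4.00 | 10 |
| oak | 5.00 | 12 |
| elm | 1.33 | 8 |
| elm | 2.50 | 14 |
| elm | 4.00 | 24 |
| elm | 5.00 | 30 |

(each reading ± 1.5 percentage points)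

- as a solid, counted per litre of solution: solid substrate
- what was read earlier has a scatter of 1.5 percentage points, one standard deviation
- at the start none of the solid substrate is in solution

* amount of target in percent of the solid substrate charged, at 25 min, 80 min and 4.0 h

Early on, the birch run stands at 5% after 1.33 h. Its last reading, 19% after 5.00 h, spread evenly over the time, gives 0.0380 h⁻¹ and so predicts 5.05% at that first reading. Within the scatter of 1.5 percentage points you therefore read the birch run as a straight line, and these readings show no lag.

Does that slope depend on the charge? The oak run gives 0.0240 h⁻¹, so birch turns its charge over 1.58 times faster, and the charge of oak is larger by the factor 1.57. Per litre, birch and oak therefore read the same gain each hour, which you can read as zero order in solid substrate.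

Does the coupling partner matter? Scaled to the charge of the elm run, birch predicts 0.0532 h⁻¹, and elm, with twice the partner, reads 0.0600 h⁻¹. That is a factor of only 1.13, so I take the order in partner as close to zero.

Pooling the three last readings, I give the flask 0.0553 h⁻¹, its charge turnover, the fraction of the solid substrate charged that becomes target per hour.

Does the line last 4.0 h? The count is 22.1% of the charge, which uses 23.3% of the partner, the limiting reagent. Birch had used 28.0% of the same partner charge on its line. My course is therefore 2.31%, 7.38% and 22.1%.

The forecast, noting that “All the curves are near linear”, gives 2.3%, 7.7% and 23%, ending higher than mine.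

The flask gives 1.98%, 7.37% and 23.0%.

    starting material ⇌ reactive form, settled at all times (K = 1.40)
    coupling partner + reactive form → target (k = 440 M⁻¹ h⁻¹)
    2 starting material → self-condensation product (k = 1.50 M⁻¹ h⁻¹)
    solid substrate ⇌ starting material, rate k4*(cs4 - [starting material]) while solid is left; crystals form when [starting material] > cs4 (solubility = 27.0 mM, k = 0.110 h⁻¹)

Over 4.0 h the flask averages 0.0575 h⁻¹, beside the charge turnover of 0.0553 h⁻¹. At 0.400 h the flask holds 0.204% starting material and 0.285% reactive form beside 1.88% target. The count for one whole charge at the charge turnover is 18.1 h, and at 40.0 h the flask stands at 0% solid substrate and 95.0% target.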